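The C18 aldehyde of the target is traced back to the unactivated equatorial 4α-methyl group of (+)-larixol, which is reached from the ring B oxygen at C6. In a single operation a 6α-alkoxy radical abstracts hydrogen from C18 and the resulting iodide is displaced. This closes the 6α,18-oxolane across C4–C5–C6, differentiates the two C4 methyl groups and fixes C4. The step exploits the syn-pentane contact between the equatorial C6–O and C4–C18 bonds on the α face of the trans-fused rings A and B. Its precursor has O6 as the only free hydroxyl, with C8 masked as the 8α,17-epoxide and C13 as a dioxolane.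

Key step: step 4

Remarks on the chemistry:
- Labdane numbering is used. C18 is the equatorial 4α-methyl carbon, C19 the axial 4β-methyl carbon, C20 the methyl carbon on C10 and C17 the carbon on C8. C15 is the side-chain carbinol carbon, and C2'–C5' are the furanone ring atoms, with C5' bonded to C15.
- Assumption: the target is the open 6α-hydroxy 18-aldehyde; in solution it may equilibrate with its 6α,18-lactol.
- The lactol and its methyl acetal are carried as mixtures of C18 epimers, which converge in the last step.
- The facial sense of the aldol step is predicted by analogy and would be checked by Mosher ester analysis of 20; if the opposite sense is found, (S)-BINOL would be used in place of (R)-BINOL.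

Step 1
Reactants: 1 (+)-larixol, labda-8(17),14-diene-6α,13S-diol
Product: 2 6α-hydroxy-14,15-dinorlabd-8(17)-en-13-one
Conditions: KMnO4, acetone, 0 °C to rt
Reagents that add atoms: none
Why: Permanganate degradation of a vinyl carbinol (dihydroxylation of the unhindered monosubstituted C14=C15 alkene, glycol cleavage and loss of both carbons) should stop at the C13 methyl ketone, because the exocyclic C8=C17 alkene is shielded by the C10 methyl group and the C9 side chain and the hindered 6α-hydroxyl is oxidised only slowly; no stereocentre is formed.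

Step 2
Reactants: 2 6α-hydroxy-14,15-dinorlabd-8(17)-en-13-one; 3 ethylene glycol
Product: 4 13,13-ethylenedioxy-14,15-dinorlabd-8(17)-en-6α-ol
Conditions: PPTS (cat.), benzene, reflux, Dean–Stark
Reagents that add atoms: none
Why: Acid-catalysed ketalisation with azeotropic removal of water protects C13 for the later hydride and oxidation steps, and the weak acid PPTS should not move the exocyclic double bond into the ring.

Step 3
Reactants: 4 13,13-ethylenedioxy-14,15-dinorlabd-8(17)-en-6α-ol
Product: 5 8α,17-epoxy-13,13-ethylenedioxy-14,15-dinorlabdan-6α-ol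
Conditions: mCPBA, NaHCO3, CH2Cl2, 0 °C
Reagents that add atoms: mCPBA, OOC(=O)c1cccc(Cl)c1
Why: Prilezhaev epoxidation in which the peracid reaches C8=C17 from the α face, because the β face is screened by the axial C10 methyl group (C20) in a 1,3 relationship to C8, so the oxygen is placed 8α and C17 8β, while the buffer keeps the acid by-product from opening the spiro-epoxide or the ketal.

Step 4
Reactants: 5 8α,17-epoxy-13,13-ethylenedioxy-14,15-dinorlabdan-6α-ol
Product: 8 6α,18:8α,17-diepoxy-13,13-ethylenedioxy-14,15-dinorlabdane, via 6α-hypoiodite 6 (not isolated), via 18-iodo-6α-alcohol 7 (not isolated)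
Conditions: PhI(OAc)2, I2, cyclohexane–CH2Cl2, visible light (tungsten lamp), 10–15 °C
Reagents that add atoms: none
Why: Acetyl hypoiodite made from PhI(OAc)2 and I2 turns the 6α-hydroxyl into hypoiodite 6, visible light breaks the O–I bond, the C6 oxygen radical takes a hydrogen atom from C18 through a chair-like six-membered transition state, iodine caps the primary radical as 7, and the hydroxyl then displaces iodide (helped by oxidation of the iodide by the excess trivalent iodine reagent) to give 8 without any new carbon–carbon bond. The closest known reaction is the hypoiodite etherification of steroidal 6β- and 11β-alcohols onto syn-axial angular methyl groups; here the relay runs between two equatorial positions that sit in the same syn-pentane arrangement as such a diaxial pair. The one ring closed is the oxolane O–C6–C5–C4–C18, formed in the 5-exo-tet mode with O6 as nucleophile and C18 as electrophile. The new stereocentre is C4, and it is fixed by the rigid trans-decalin, since in models only the 4α-methyl carbon lies about 2.5 Å from the 6α-oxygen, whereas C19 is gauche on the far side and C20 and C17 are anti to the C6–O bond on the β face. The step needs hydrogen transfer to outrun β-scission of the C5–C6 bond and needs O6 to be the only oxygen radical: the short O···H–C18 contact, a non-polar medium and a low temperature serve the first, the epoxide at C8 and the ketal at C13 serve the second, and the excess iodane re-oxidises hydrogen iodide before it can open the epoxide.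

Step 5
Reactants: 8 6α,18:8α,17-diepoxy-13,13-ethylenedioxy-14,15-dinorlabdane
Product: 9 6α,18-epoxy-13,13-ethylenedioxy-14,15-dinorlabdan-8α-ol
Conditions: LiAlH4, THF, 0 °C to reflux
Reagents that add atoms: none
Why: Hydride opening of the epoxide by SN2 attack at the primary carbon C17 does not touch the C8–O bond, so the 8α-oxygen set in step 3 is kept and C17 becomes the axial 8β-methyl group, while the oxolane and the dioxolane are inert to LiAlH4.

Step 6
Reactants: 9 6α,18-epoxy-13,13-ethylenedioxy-14,15-dinorlabdan-8α-ol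
Product: 10 13,13-ethylenedioxy-8α-hydroxy-14,15-dinorlabdan-18,6α-olide
Conditions: RuCl3·xH2O (cat.), NaIO4, CCl4–MeCN–H2O, rt
Reagents that add atoms: sodium periodate, [Na+].[O-]I(=O)(=O)=O
Why: RuO4 formed in the flask oxidises an ether methylene to the ester carbonyl (the usual conversion of tetrahydrofurans into γ-lactones), and C18 is the only such methylene, because the other α-carbon, C6, carries one axial hydrogen flanked by the C19 and C20 methyl groups, the tertiary alcohol has no carbinol hydrogen, and any ketal cleaved in the acidic aqueous medium converges in step 7.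

Step 7
Reactants: 10 13,13-ethylenedioxy-8α-hydroxy-14,15-dinorlabdan-18,6α-olide
Product: 11 8α-hydroxy-13-oxo-14,15-dinorlabdan-18,6α-olide
Conditions: 1 M HCl, THF, rt
Reagents that add atoms: water, O
Why: Acid-catalysed hydrolysis of the dioxolane frees the methyl ketone under conditions that the lactone and the tertiary alcohol tolerate, and the water present prevents dehydration of the δ-hydroxy ketone to a cyclic enol ether.

Step 8
Reactants: 11 8α-hydroxy-13-oxo-14,15-dinorlabdan-18,6α-olide; 12 triethyl phosphonoacetate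
Product: 13 ethyl (13E)-8α-hydroxy-18-oxo-6α,18-epoxylabd-13-en-15-oate
Conditions: NaH (less than the phosphonate), THF, 0 °C to 40 °C
Reagents that add atoms: none
Why: Horner–Wadsworth–Emmons olefination, in which reversible addition and the less crowded oxaphosphetane place the ester trans to the C12 chain so that the 13E ester should predominate (the minor 13Z isomer is removed by chromatography), and the stabilised phosphonate anion, kept free of excess NaH, is too weak a base to deprotonate the tertiary alcohol for an oxa-Michael closure or to open the lactone.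

Step 9
Reactants: 13 ethyl (13E)-8α-hydroxy-18-oxo-6α,18-epoxylabd-13-en-15-oate
Product: 14 (13E)-6α,18-epoxylabd-13-ene-8α,15,18-triol (lactol, C18 epimers)
Conditions: iBu2AlH (DIBAL-H, excess), CH2Cl2, −78 °C; aqueous potassium sodium tartrate
Reagents that add atoms: none
Why: Low-temperature reduction with iBu2AlH takes the conjugated ester to the allylic alcohol by 1,2-addition and stops the lactone at the lactol, because its tetrahedral aluminium alkoxide does not collapse at −78 °C, without touching the double-bond geometry or any ring stereocentre.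

Step 10
Reactants: 14 (13E)-6α,18-epoxylabd-13-ene-8α,15,18-triol
Product: 15 (13E)-18-methoxy-6α,18-epoxylabd-13-ene-8α,15-diol (C18 epimers)
Conditions: MeOH, PPTS (cat.), rt
Reagents that add atoms: methanol, CO
Why: Acid-catalysed acetalisation of the lactol through its cyclic oxocarbenium ion masks the C18 aldehyde for the aldol step, PPTS in methanol being too weak to ionise the primary allylic alcohol or dehydrate the tertiary one, and the new acetal centre forms as an epimer mixture that is removed in step 14.

Step 11
Reactants: 15 (13E)-18-methoxy-6α,18-epoxylabd-13-ene-8α,15-diol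
Product: 16 (13E)-8α-hydroxy-18-methoxy-6α,18-epoxylabd-13-en-15-al (C18 epimers)
Conditions: MnO2, CH2Cl2, rt
Reagents that add atoms: none
Why: Selective allylic oxidation, since MnO2 oxidises only the allylic alcohol, does not isomerise the 13E double bond and leaves the tertiary alcohol and the acetal alone.

Step 12
Reactants: 17 4-methyl-2(5H)-furanone
Product: 18 4-methyl-2-(trimethylsilyloxy)furan
Conditions: TMSOTf, Et3N, Et2O, 0 °C; distillation
Reagents that add atoms: trimethylsilyl triflate, C[Si](C)(C)OS(=O)(=O)C(F)(F)F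
Why: Soft enolisation (silyl dienol ether formation), in which O-silylation of the lactone carbonyl by TMSOTf and removal of a γ-hydrogen at C5 by Et3N give the aromatic 2-silyloxyfuran.

Step 13
Reactants: 16 (13E)-8α-hydroxy-18-methoxy-6α,18-epoxylabd-13-en-15-al; 18 4-methyl-2-(trimethylsilyloxy)furan
Product: 20 (13E,15S)-18-methoxy-15-[(2S)-3-methyl-5-oxo-2,5-dihydrofuran-2-yl]-6α,18-epoxylabd-13-ene-8α,15-diol (C18 epimers), via 15-O-trimethylsilyl ether 19 (not isolated)
Conditions: Ti(OiPr)4 (20 mol%), (R)-BINOL (20 mol%), Et2O, −20 °C; then citric acid, MeOH, 0 °C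
Reagents that add atoms: none
Why: Catalytic enantioselective vinylogous Mukaiyama aldol addition, in which the catalyst formed from Ti(OiPr)4 and (R)-BINOL activates the aldehyde, the furan attacks through C5 and the silyl group passes to the aldolate oxygen; an open transition state in which the alkenyl residue avoids the furan 4-methyl group should give the threo relationship, and the (R)-BINOL catalyst is expected to leave the Re face of the aldehyde open (as in allylations and aldol additions of unbranched aldehydes), which would set C15 and C5' both S under catalyst control because the decalin stereocentres are five or more bonds away, while the weakly acidic titanium alkoxide should not ionise the methyl acetal; Mosher ester analysis of 20 would confirm the configuration at C15.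

Step 14
Reactants: 20 (13E,15S)-18-methoxy-15-[(2S)-3-methyl-5-oxo-2,5-dihydrofuran-2-yl]-6α,18-epoxylabd-13-ene-8α,15-diol
Product: 21 (13E,15S)-6α,8α,15-trihydroxy-15-[(2S)-3-methyl-5-oxo-2,5-dihydrofuran-2-yl]labd-13-en-18-al (target)
Conditions: AcOH–THF–H2O (3:1:1), rt
Reagents that add atoms: water, O
Why: Acid-catalysed hydrolysis of the cyclic mixed acetal gives from both C18 epimers the same lactol, which opens to the 6α-hydroxy 18-aldehyde, and aqueous acetic acid is weak enough to spare the allylic C15 alcohol, the tertiary C8 alcohol and the butenolide.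

Compound list
1 | (+)-larixol, labda-8(17),14-diene-6α,13S-diol | C=C[C@@](C)(O)CC[C@@H]1[C@@]2(C)CCCC(C)(C)[C@@H]2[C@@H](O)CC1=C | starting material
2 | 6α-hydroxy-14,15-dinorlabd-8(17)-en-13-one | CC(=O)CC[C@@H]1[C@@]2(C)CCCC(C)(C)[C@@H]2[C@@H](O)CC1=C | intermediate
3 | ethylene glycol | OCCO | starting material
4 | 13,13-ethylenedioxy-14,15-dinorlabd-8(17)-en-6α-ol | CC1(OCCO1)CC[C@@H]1[C@@]2(C)CCCC(C)(C)[C@@H]2[C@@H](O)CC1=C | intermediate
5 | 8α,17-epoxy-13,13-ethylenedioxy-14,15-dinorlabdan-6α-ol | CC1(OCCO1)CC[C@@H]1[C@@]2(C)CCCC(C)(C)[C@@H]2[C@@H](O)C[C@@]1(C3)O3 | intermediate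
6 | 6α-hypoiodite of 5 | CC1(OCCO1)CC[C@@H]1[C@@]2(C)CCCC(C)(C)[C@@H]2[C@@H](OI)C[C@@]1(C3)O3 | intermediate
7 | 8α,17-epoxy-13,13-ethylenedioxy-18-iodo-14,15-dinorlabdan-6α-ol | CC1(OCCO1)CC[C@@H]1[C@@]2(C)CCC[C@@](C)(CI)[C@@H]2[C@@H](O)C[C@@]1(C3)O3 | intermediate
8 | 6α,18:8α,17-diepoxy-13,13-ethylenedioxy-14,15-dinorlabdane | CC1(OCCO1)CC[C@@H]1[C@@]2(C)CCC[C@@](C)(CO3)[C@@H]2[C@@H]3C[C@@]1(C4)O4 | intermediate
9 | 6α,18-epoxy-13,13-ethylenedioxy-14,15-dinorlabdan-8α-ol | CC1(OCCO1)CC[C@@H]1[C@@]2(C)CCC[C@@](C)(CO3)[C@@H]2[C@@H]3C[C@@]1(C)O | intermediate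
10 | 13,13-ethylenedioxy-8α-hydroxy-14,15-dinorlabdan-18,6α-olide | CC1(OCCO1)CC[C@@H]1[C@@]2(C)CCC[C@@](C)(C(=O)O3)[C@@H]2[C@@H]3C[C@@]1(C)O | intermediate
11 | 8α-hydroxy-13-oxo-14,15-dinorlabdan-18,6α-olide | CC(=O)CC[C@@H]1[C@@]2(C)CCC[C@@](C)(C(=O)O3)[C@@H]2[C@@H]3C[C@@]1(C)O | intermediate
12 | triethyl phosphonoacetate | CCOC(=O)CP(=O)(OCC)OCC | starting material
13 | ethyl (13E)-8α-hydroxy-18-oxo-6α,18-epoxylabd-13-en-15-oate | CCOC(=O)/C=C(\C)CC[C@@H]1[C@@]2(C)CCC[C@@](C)(C(=O)O3)[C@@H]2[C@@H]3C[C@@]1(C)O | intermediate
14 | (13E)-6α,18-epoxylabd-13-ene-8α,15,18-triol (lactol, C18 epimers) | OC/C=C(\C)CC[C@@H]1[C@@]2(C)CCC[C@@](C)(C(O)O3)[C@@H]2[C@@H]3C[C@@]1(C)O | intermediate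
15 | (13E)-18-methoxy-6α,18-epoxylabd-13-ene-8α,15-diol (C18 epimers) | OC/C=C(\C)CC[C@@H]1[C@@]2(C)CCC[C@@](C)(C(OC)O3)[C@@H]2[C@@H]3C[C@@]1(C)O | intermediate
16 | (13E)-8α-hydroxy-18-methoxy-6α,18-epoxylabd-13-en-15-al (C18 epimers) | O=C/C=C(\C)CC[C@@H]1[C@@]2(C)CCC[C@@](C)(C(OC)O3)[C@@H]2[C@@H]3C[C@@]1(C)O | intermediate
17 | 4-methyl-2(5H)-furanone | CC1=CC(=O)OC1 | starting material
18 | 4-methyl-2-(trimethylsilyloxy)furan | Cc1coc(O[Si](C)(C)C)c1 | intermediate
19 | 15-O-trimethylsilyl ether of 20 | CC1=CC(=O)O[C@@H]1[C@@H](O[Si](C)(C)C)/C=C(\C)CC[C@@H]1[C@@]2(C)CCC[C@@](C)(C(OC)O3)[C@@H]2[C@@H]3C[C@@]1(C)O | intermediate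
20 | (13E,15S)-18-methoxy-15-[(2S)-3-methyl-5-oxo-2,5-dihydrofuran-2-yl]-6α,18-epoxylabd-13-ene-8α,15-diol (C18 epimers) | CC1=CC(=O)O[C@@H]1[C@@H](O)/C=C(\C)CC[C@@H]1[C@@]2(C)CCC[C@@](C)(C(OC)O3)[C@@H]2[C@@H]3C[C@@]1(C)O | intermediate
21 | (13E,15S)-6α,8α,15-trihydroxy-15-[(2S)-3-methyl-5-oxo-2,5-dihydrofuran-2-yl]labd-13-en-18-al | CC1=CC(=O)O[C@@H]1[C@@H](O)/C=C(\C)CC[C@@H]1[C@@]2(C)CCC[C@@](C)(C=O)[C@@H]2[C@@H](O)C[C@@]1(C)O | target

Total step count: 14.
Longest linear sequence: 13 steps (steps 1–11, 13 and 14 from 1); step 12 is a one-step side branch.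

Steps most likely to fail

Step 4. The oxygen radical may cleave the C5–C6 bond faster than it abstracts hydrogen. Alternatively, hydrogen transfer may succeed and the iodine chemistry behind it fail, through slow displacement at the neopentyl carbon C18 on the way to a strained ring, or through opening of the epoxide by iodide and acetic acid. The fallback is a nitrite photolysis, which needs neither iodine nor a ring closure at C18 and delivers C18 at the aldehyde level. It answers the second kind of failure; the radical is the same, so against fragmentation only temperature and solvent remain. It sets out from 5 and comes back at 10, so that steps 4 to 6 are bypassed. Alcohol 5 is esterified with NOCl in pyridine at −20 °C to the 6α-nitrite ester F1. Irradiation (mercury lamp, Pyrex, benzene, 10 °C) gives the oxygen radical, nitric oxide caps C18 after the hydrogen transfer, and the nitroso dimer is isomerised in warm 2-propanol to the C18 aldoxime F2. Buffered reductive deoximation (TiCl3, NH4OAc, aqueous dioxane, rt) gives the 6α,18-lactol F3 with epoxide and ketal in place. LiAlH4 in THF reduces the lactol and opens the epoxide at C17 to give the 6α,8α,18-triol F4. TEMPO (cat.) and PhI(OAc)2 in CH2Cl2 then oxidise the primary C18 alcohol, and the lactol that forms with the 6α-hydroxyl is oxidised on to lactone 10.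

Step 13. The nearest stereocentre is far down the chain and gives the catalyst no help, so facial selectivity may be poor. The furan 4-methyl group may also erode the threo preference, and a β,β-disubstituted enal may turn the catalyst over slowly. The fallback controls both centres with an auxiliary in a syn-glycolate aldol addition and builds the butenolide ring afterwards. It sets out from 16 and comes back at 21, at the cost of six more steps. Aldehyde 16 is added to the dibutylboron enolate of (R)-4-benzyl-3-[(4-methoxybenzyloxy)acetyl]oxazolidin-2-one (Bu2BOTf, Et3N, CH2Cl2, −78 to 0 °C) to give the syn-aldol imide F5, in which C15 and the PMB-oxy carbon (the later C5') have the configuration of the target. Transamination (MeONHMe·HCl, AlMe3, 0 °C) gives the Weinreb amide F6. Silylation of the C15 hydroxyl (TESCl, imidazole) gives the silyl ether F7, and MeMgBr gives the methyl ketone F8. DDQ in buffered wet CH2Cl2 removes the PMB group to give the α-hydroxy ketone F9. Ph3P=C=C=O in toluene at 80 °C acylates the hydroxyl and closes the ring by intramolecular Wittig reaction to give the silylated butenolide F10. The conditions of step 14 then remove the TES group and open the acetal to give 21.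

Step 9. The two carbonyl groups may be reduced at unequal rates, so that conditions which complete one reduction spoil the other: the neopentyl lactone may lag behind the ester, or be over-reduced once the mixture is warmed. The fallback separates the two reductions by carrying C13 as a carbinol while C18 is adjusted, and olefinates afterwards. It sets out from 11 and comes back at 15. iBu2AlH at −78 °C reduces the ketone and the lactone of 11 to the lactol carbinol F11 (C13 and C18 epimers). MeOH and PPTS give the methyl acetal carbinol F12. Dess–Martin periodinane (NaHCO3, CH2Cl2) oxidises only the secondary C13 alcohol to give the acetal methyl ketone F13. Olefination as in step 8 gives the 13E ester acetal F14, and iBu2AlH then has a single ester to reduce, giving 15.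

Further compounds
F1 | step 4 | 6α-nitrite ester of 5 | CC1(OCCO1)CC[C@@H]1[C@@]2(C)CCCC(C)(C)[C@@H]2[C@@H](ON=O)C[C@@]1(C3)O3
F2 | step 4 | 8α,17-epoxy-13,13-ethylenedioxy-6α-hydroxy-14,15-dinorlabdan-18-al (E)-oxime | CC1(OCCO1)CC[C@@H]1[C@@]2(C)CCC[C@@](C)(/C=N/O)[C@@H]2[C@@H](O)C[C@@]1(C3)O3
F3 | step 4 | 6α,18:8α,17-diepoxy-13,13-ethylenedioxy-14,15-dinorlabdan-18-ol (lactol, C18 epimers) | CC1(OCCO1)CC[C@@H]1[C@@]2(C)CCC[C@@](C)(C(O)O3)[C@@H]2[C@@H]3C[C@@]1(C4)O4
F4 | step 4 | 13,13-ethylenedioxy-14,15-dinorlabdane-6α,8α,18-triol | CC1(OCCO1)CC[C@@H]1[C@@]2(C)CCC[C@@](C)(CO)[C@@H]2[C@@H](O)C[C@@]1(C)O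
F5 | step 13 | syn-aldol imide, (R)-4-benzyl-3-acyl-oxazolidin-2-one with 15S-hydroxyl and PMB-oxy carbon as in the target | COc1ccc(CO[C@@H](C(=O)N2[C@H](Cc3ccccc3)COC2=O)[C@@H](O)/C=C(\C)CC[C@@H]2[C@@]3(C)CCC[C@@](C)(C(OC)O4)[C@@H]3[C@@H]4C[C@@]2(C)O)cc1
F6 | step 13 | N-methoxy-N-methyl amide of the syn-aldol acid | COc1ccc(CO[C@@H](C(=O)N(C)OC)[C@@H](O)/C=C(\C)CC[C@@H]2[C@@]3(C)CCC[C@@](C)(C(OC)O4)[C@@H]3[C@@H]4C[C@@]2(C)O)cc1
F7 | step 13 | 15-O-triethylsilyl ether of F6 | COc1ccc(CO[C@@H](C(=O)N(C)OC)[C@@H](O[Si](CC)(CC)CC)/C=C(\C)CC[C@@H]2[C@@]3(C)CCC[C@@](C)(C(OC)O4)[C@@H]3[C@@H]4C[C@@]2(C)O)cc1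
F8 | step 13 | α-(4-methoxybenzyloxy) methyl ketone | COc1ccc(CO[C@@H](C(C)=O)[C@@H](O[Si](CC)(CC)CC)/C=C(\C)CC[C@@H]2[C@@]3(C)CCC[C@@](C)(C(OC)O4)[C@@H]3[C@@H]4C[C@@]2(C)O)cc1
F9 | step 13 | α-hydroxy methyl ketone | O[C@@H](C(C)=O)[C@@H](O[Si](CC)(CC)CC)/C=C(\C)CC[C@@H]1[C@@]2(C)CCC[C@@](C)(C(OC)O3)[C@@H]2[C@@H]3C[C@@]1(C)O
F10 | step 13 | 15-O-triethylsilyl ether of 20 | CC1=CC(=O)O[C@@H]1[C@@H](O[Si](CC)(CC)CC)/C=C(\C)CC[C@@H]1[C@@]2(C)CCC[C@@](C)(C(OC)O3)[C@@H]2[C@@H]3C[C@@]1(C)O
F11 | step 9 | 6α,18-epoxy-14,15-dinorlabdane-8α,13,18-triol (C13 and C18 epimers) | CC(O)CC[C@@H]1[C@@]2(C)CCC[C@@](C)(C(O)O3)[C@@H]2[C@@H]3C[C@@]1(C)O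
F12 | step 9 | 18-methoxy-6α,18-epoxy-14,15-dinorlabdane-8α,13-diol (C13 and C18 epimers) | CC(O)CC[C@@H]1[C@@]2(C)CCC[C@@](C)(C(OC)O3)[C@@H]2[C@@H]3C[C@@]1(C)O
F13 | step 9 | 8α-hydroxy-18-methoxy-6α,18-epoxy-14,15-dinorlabdan-13-one (C18 epimers) | CC(=O)CC[C@@H]1[C@@]2(C)CCC[C@@](C)(C(OC)O3)[C@@H]2[C@@H]3C[C@@]1(C)O
F14 | step 9 | ethyl (13E)-8α-hydroxy-18-methoxy-6α,18-epoxylabd-13-en-15-oate (C18 epimers) | CCOC(=O)/C=C(\C)CC[C@@H]1[C@@]2(C)CCC[C@@](C)(C(OC)O3)[C@@H]2[C@@H]3C[C@@]1(C)O
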